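Compound numbers are those of the steps and of the compound list below. Isoflavone numbering is used: rings A and C form the chromenone, ring B is primed, ring D is doubly primed (O1'', C2'', C3'', C4'').

## Analysis of the target

Compound 18 is an isoflavone. Ring A and the pyranone ring C make up a 5,7-dihydroxychromen-4-one, and C3 of ring C carries ring B. Ring B is substituted on four neighbouring carbons: C1' (bond to C3), C2' (free hydroxyl), C3' (the benzylic methylene C4'') and C4' (the ether oxygen O1''). C3' and C4' are shared with the dihydropyran ring D, so rings B and D together are a 3-hydroxy-2,2-dimethylchroman. The only stereocenter is C3'', an (S)-configured secondary carbinol between the methylene C4'' and the quaternary, oxygen-bearing C2''; as it stands alone, only its absolute configuration has to be controlled. The sensitive groups are the three phenols (the C5 hydroxyl is chelated to the C4 carbonyl), the C2=C3 enone of ring C, which strong base opens and hydrogen can over-reduce, and the tertiary alkyl aryl ether next to the carbinol, which strong acid can ionise. The difficulty is threefold: an isolated carbinol must be made as one enantiomer without a neighbouring control element, ring B needs four contiguous substituents with ring D closed onto the C4' oxygen and not the C2' oxygen, and the isoflavone has to be assembled around this electron-rich ring. The strategy rests on two facts: C3' lies between the oxygenated carbons C2' and C4', so before ring D closes it is the central carbon of a symmetric 1,3-dioxygenated benzene; and the chain C4''H2–C3''H(OH)–C2'' corresponds atom for atom to C3, C2 and C1 of L-malic acid 3, which has the same (S) configuration and carries on C4 a carboxyl group exactly where the bond to C3' is needed.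

## Retrosynthetic reasoning

**18 to 17.** The three phenolic O–H bonds are traced back to benzyl ethers. They leave under neutral hydrogenolysis, which neither ionises ring D nor opens ring C. The C3'' hydroxyl stays free.

**17 to 15 (through 16).** The O1–C2 bond is cut and ring B is moved from C3 back to the neighbouring carbon, which turns the isoflavone into the 2'-hydroxychalcone 15. This traces C2 to an aldehyde carbon on ring B and C3/C4 to an acetyl group on ring A, so the two aromatic halves can be joined by a simple condensation. The forward reaction is an oxidative 1,2-aryl shift. It needs an electron-rich migrating ring, and ring B has oxygen ortho and para to C1'.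

**15 to 12 and 14.** The enone C=C bond is cut to the aldehyde 12 and the acetophenone 14. Compound 14 comes from 13 by two-fold benzylation; the chelated hydroxyl that remains later becomes O1.

**12 to 11 to 10.** The benzyl group is removed and the C1'–CHO bond is cut. In 10 the only free phenol is the C2' hydroxyl and C1' is the only open position ortho to it. A phenoxide-directed ortho-formylation therefore has no regiochemical choice, whereas an undirected electrophile could also attack C5'.

**10 to 9 to 8.** The O1''–C2'' bond is cut, opening ring D to a tertiary carbinol and a phenol. The two phenols of 9 are equivalent, so the closure cannot go the wrong way. The forward reaction ionises the tertiary carbon and leaves the C3''–O bond alone. Compound 9 comes from 8 by unmasking the phenols.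

**8 to 7.** The two C2''–CH3 bonds are cut. The tertiary carbinol comes from a carbonyl at the carboxyl level, the dioxolanone of 7, which takes two methyl nucleophiles and sheds its acetonide in the same operation. The protecting group of the hydroxy acid is thus also its activating group.

**7 to 2 and 6.** The C3'–C4'' bond is cut. This is the bond between the aromatic part and the chiral side chain. Cutting it leaves the symmetric aryl iodide 2 and a three-carbon fragment 6 whose activated carboxyl group is the handle that is exchanged for the aryl carbon. The carbon that becomes reactive is a CH2 group, so the stereocenter is only a spectator. A cut at C4''–C3'' would force the stereocenter to be created in the bond-forming step, and closing ring D first would destroy the symmetry that makes 2 simple.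

**6 to 4 and 5; 4 to 3; 2 to 1.** The redox-active ester 6 is the ester of acid 4 with N-hydroxyphthalimide 5. Acid 4 is L-malic acid 3 with its α-hydroxy acid unit tied up as an acetonide, and 2 is the bis-methoxymethyl ether of 2-iodoresorcinol 1.

## Alternatives that were turned down

**Alternative 1:** Ring D is disconnected at O1''–C2'' at the very end.
- **Key step:** the silyl ether A2 carries an (S)-configured 2,2-dimethyloxirane on C3'. Buffered TBAF frees its C4' phenol, and camphorsulfonic acid then drives attack on the tertiary epoxide carbon to give the tri-O-benzyl ether A1.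
- **For:** acid-promoted 6-endo opening of such epoxides is well precedented, the C3''–O bond is never broken, and the synthesis is convergent. A1 is the same compound as 17.
- **Against:** the stereocenter must come from a reagent-controlled epoxidation of a trisubstituted alkene on an electron-rich arene, whose selectivity is not assured. The acid-labile epoxide must be introduced late or survive the isoflavone chemistry. Attack in the 5-exo mode at the secondary carbon competes. The two oxygens flanking C3' must be differentiated from the start (benzyl on C2', silyl on C4').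
- **Comparison:** this alternative is stronger on the ring closure itself, and it is kept as the fallback for step 7. The chosen strategy offers in its place an absolute configuration taken from the chiral pool, with no enantioselective step, and a closure whose direction is settled by symmetry.

**Alternative 2:** The C3–C4 bond of ring C is disconnected.
- **Key step:** BF3·OEt2 opens the chalcone epoxide A4 at the benzylic carbon and the aroyl group migrates to it, giving the formyl ketone A3.
- **For:** no thallium is needed, and the electron-rich ring B stabilises the benzylic cation, so the epoxide should open at the right carbon.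
- **Against:** it needs an extra epoxidation. The ring A ketone has both ortho oxygens benzylated, which slows the condensation. A3 is a β-keto aldehyde that is prone to deformylation. Closing ring C then requires removal of an ortho benzyl group on ring A, and the Lewis acid can attack benzyl ethers.
- **Comparison:** as an end game it is one step longer than steps 12 and 13 and stronger on reagent toxicity. It says nothing about ring D or C3'': the (3S)-chroman must exist beforehand. The chosen strategy supplies exactly that part and keeps the one-flask thallium sequence for the core.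

**Alternative 3:** The C3–C1' bond is disconnected by a 2,3-aryl shift in a flavanone.
- **Key step:** PhI(OH)OTs (trivalent iodine) iodinates the C3 enol of flavanone A6, ring B moves from C2 to C3 with loss of iodobenzene, and proton loss gives the tetra-O-benzyl ether A5.
- **For:** no thallium, a flavanone is easy to reach from a 2'-hydroxychalcone, and ring B migrates well.
- **Against:** it adds the chalcone-to-flavanone step, dehydrogenation without migration competes, and the C3'' hydroxyl is benzylated as well.
- **Comparison:** it is equal or stronger on reagent safety and one step longer. Like alternative 2 it leaves ring D and the stereocenter unsolved. Its chemistry is kept as the fallback for step 12.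

Key step: step 4

Remark: the secondary C3'' hydroxyl is carried unprotected from compound 8 to the end, since no later reagent (carbonate base, hydroxide, the thallium salt, hydrogen over palladium) is expected to touch it.

Remark: the silyl group of A2 is taken to be tert-butyldimethylsilyl.

## Route

**Step 1**
Reactants: 1 2-iodoresorcinol (2-iodobenzene-1,3-diol)
Product: 2 2-iodo-1,3-bis(methoxymethoxy)benzene
Conditions: MOMCl (2.5 equiv), i-Pr2NEt (3 equiv), CH2Cl2, 0 °C to rt
Reagents that add atoms: chloromethyl methyl ether, COCCl
Why: O-alkylation of both phenols with an α-chloro ether (Williamson-type etherification); the methoxymethyl group is the smallest base-stable phenol protection and so crowds the iodine least in step 4.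

**Step 2**
Reactants: 3 L-malic acid
Product: 4 [(4S)-2,2-dimethyl-5-oxo-1,3-dioxolan-4-yl]acetic acid
Conditions: 2,2-dimethoxypropane (solvent), p-TsOH·H2O (2 mol%), rt
Reagents that add atoms: 2,2-dimethoxypropane, COC(C)(C)OC
Why: Acid-catalysed transacetalisation; the α-hydroxy acid closes to the five-membered dioxolanone in preference to the six-membered isomer, which leaves the β-carboxyl free and does not touch the stereocenter.

**Step 3**
Reactants: 4 [(4S)-2,2-dimethyl-5-oxo-1,3-dioxolan-4-yl]acetic acid; 5 N-hydroxyphthalimide
Product: 6 1,3-dioxoisoindolin-2-yl 2-[(4S)-2,2-dimethyl-5-oxo-1,3-dioxolan-4-yl]acetate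
Conditions: DIC (1.1 equiv), DMAP (5 mol%), CH2Cl2, 0 °C to rt
Reagents that add atoms: none
Why: Steglich-type carbodiimide esterification of the free carboxyl; the dioxolanone is inert to these conditions and the product is used soon after filtration through silica.

**Step 4**
Reactants: 2 2-iodo-1,3-bis(methoxymethoxy)benzene; 6 1,3-dioxoisoindolin-2-yl 2-[(4S)-2,2-dimethyl-5-oxo-1,3-dioxolan-4-yl]acetate
Product: 7 (5S)-5-[2,6-bis(methoxymethoxy)benzyl]-2,2-dimethyl-1,3-dioxolan-4-one
Conditions: 6 (1.5 equiv), NiCl2·glyme (20 mol%), 2,2'-bipyridine (20 mol%), AgNO3 (0.3 equiv), Mg anode, reticulated vitreous carbon cathode, undivided cell, constant current, NMP, rt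
Reagents that add atoms: none
Why: The closest known reaction type is the nickel-catalysed electroreductive decarboxylative arylation of N-hydroxyphthalimide esters with aryl iodides, a reductive cross-electrophile coupling, and it is used here as such. The cathode reduces the bipyridine complex of NiCl2 from divalent to low-valent nickel (zerovalent or monovalent), which inserts into the C–I bond of 2; the two ortho oxygens crowd this site but can also hold the metal. Single-electron transfer to 6 gives a radical anion that breaks down to the phthalimide anion, CO2 and the primary radical at the future C4''. The aryl nickel species captures this radical and reductive elimination from trivalent nickel forms C3'–C4''; the magnesium anode supplies the electrons and silver plated onto the cathode from AgNO3 keeps the working potential mild. No ring is closed and no stereocenter is created: the radical sits on the CH2 carbon, one atom away from the (S) centre, whose four bonds are never broken, so the configuration of 3 passes into 7 unchanged. The selectivity needed is cross-coupling over hydrodeiodination of 2 and over reduction or dimerisation of the radical; a primary, unhindered radical and the excess of 6 favour capture at the crowded nickel centre. Regiochemistry is fixed by the position of the iodine, and because 2 is symmetric either oxygen can later close ring D.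

**Step 5**
Reactants: 7 (5S)-5-[2,6-bis(methoxymethoxy)benzyl]-2,2-dimethyl-1,3-dioxolan-4-one
Product: 8 (2S)-1-[2,6-bis(methoxymethoxy)phenyl]-3-methylbutane-2,3-diol
Conditions: MeMgBr (5 equiv), THF, −40 to 0 °C; aq. NH4Cl
Reagents that add atoms: methylmagnesium bromide, C[Mg]Br
Why: Double Grignard addition to the lactone carbonyl; the first adduct collapses with loss of the acetonide as acetone (taken up by excess reagent) and unmasks the C3'' alkoxide, the second addition gives the tertiary carbinol. Addition to this activated ester should outrun enolisation at low temperature, so the (S) centre is kept.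

**Step 6**
Reactants: 8 (2S)-1-[2,6-bis(methoxymethoxy)phenyl]-3-methylbutane-2,3-diol
Product: 9 2-[(2S)-2,3-dihydroxy-3-methylbutyl]benzene-1,3-diol
Conditions: HCl (1 M in MeOH), 40 °C
Reagents that add atoms: none
Why: Acid-catalysed acetal exchange removes both methoxymethyl groups as volatile dimethoxymethane; it is run separately from the ring closure so that no formaldehyde equivalent is present when the electron-rich ring later meets stronger acid.

**Step 7**
Reactants: 9 2-[(2S)-2,3-dihydroxy-3-methylbutyl]benzene-1,3-diol
Product: 10 (3S)-2,2-dimethylchroman-3,5-diol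
Conditions: p-TsOH·H2O (20 mol%), 1,2-dichloroethane, 70 °C, high dilution
Reagents that add atoms: none
Why: Acid-catalysed cyclodehydration (intramolecular SN1 etherification): the tertiary carbinol ionises and a phenol oxygen captures the cation in a six-membered closure that forms O1''–C2''. The two phenols are equivalent, so only one product is possible, and the C3''–O bond is not involved, so the (S) configuration is retained.

**Step 8**
Reactants: 10 (3S)-2,2-dimethylchroman-3,5-diol
Product: 11 (3S)-3,5-dihydroxy-2,2-dimethylchroman-6-carbaldehyde
Conditions: MgCl2 (3 equiv), Et3N (6 equiv), (CH2O)n (8 equiv), MeCN, reflux; aq. HCl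
Reagents that add atoms: paraformaldehyde (as formaldehyde), C=O
Why: Casnati–Skattebøl ortho-formylation: the magnesium phenoxide delivers formaldehyde to the ortho carbon through a chelate and a second formaldehyde oxidises the benzylic alkoxide by hydride transfer. C6 of the chroman (C1' of ring B) is the only free ortho position, so the para position is not attacked.

**Step 9**
Reactants: 11 (3S)-3,5-dihydroxy-2,2-dimethylchroman-6-carbaldehyde
Product: 12 (3S)-5-(benzyloxy)-3-hydroxy-2,2-dimethylchroman-6-carbaldehyde
Conditions: BnBr (1.1 equiv), K2CO3 (2 equiv), DMF, rt to 50 °C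
Reagents that add atoms: benzyl bromide, BrCc1ccccc1
Why: Williamson etherification; carbonate deprotonates only the phenol, so the secondary alcohol stays free.

**Step 10**
Reactants: 13 2,4,6-trihydroxyacetophenone
Product: 14 1-[2,4-bis(benzyloxy)-6-hydroxyphenyl]ethan-1-one
Conditions: BnBr (2.1 equiv), K2CO3 (2.2 equiv), DMF, rt
Reagents that add atoms: benzyl bromide, BrCc1ccccc1
Why: Williamson etherification that stops after two alkylations, because the last hydroxyl is hydrogen-bonded to the carbonyl and is the least nucleophilic.

**Step 11**
Reactants: 12 (3S)-5-(benzyloxy)-3-hydroxy-2,2-dimethylchroman-6-carbaldehyde; 14 1-[2,4-bis(benzyloxy)-6-hydroxyphenyl]ethan-1-one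
Product: 15 (2E)-1-[2,4-bis(benzyloxy)-6-hydroxyphenyl]-3-[(3S)-5-(benzyloxy)-3-hydroxy-2,2-dimethylchroman-6-yl]prop-2-en-1-one
Conditions: KOH (50% aq., excess), EtOH/THF, rt
Reagents that add atoms: none
Why: Claisen–Schmidt condensation of a non-enolisable aldehyde with a methyl ketone; E1cB loss of water gives the conjugated (E)-enone, and the carbinol and benzyl ethers are stable to hydroxide.

**Step 12**
Reactants: 15 (2E)-1-[2,4-bis(benzyloxy)-6-hydroxyphenyl]-3-[(3S)-5-(benzyloxy)-3-hydroxy-2,2-dimethylchroman-6-yl]prop-2-en-1-one
Product: 17 5,7-bis(benzyloxy)-3-[(3S)-5-(benzyloxy)-3-hydroxy-2,2-dimethylchroman-6-yl]-4H-chromen-4-one, via rearranged dimethyl acetal 16 (not isolated)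
Conditions: Tl(NO3)3·3H2O (1.2 equiv), MeOH/HC(OMe)3, rt; then 10% aq. HCl, 50 °C
Reagents that add atoms: none
Why: Oxidative 1,2-aryl shift of a 2'-hydroxychalcone with trivalent thallium: methanol adds to the β-carbon and thallium to the α-carbon, the electron-rich ring B migrates as monovalent thallium leaves, and a second methanol gives acetal 16. Acid then closes the chelated hydroxyl onto the acetal carbon and loss of methanol forms ring C with ring B on C3.

**Step 13**
Reactants: 17 5,7-bis(benzyloxy)-3-[(3S)-5-(benzyloxy)-3-hydroxy-2,2-dimethylchroman-6-yl]-4H-chromen-4-one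
Product: 18 5,7-dihydroxy-3-[(3S)-3,5-dihydroxy-2,2-dimethylchroman-6-yl]-4H-chromen-4-one (CNP0318808.1)
Conditions: H2 (1 atm), 10% Pd/C, EtOAc/MeOH, rt, stopped at three equivalents of H2
Reagents that add atoms: none
Why: Hydrogenolysis of three aryl benzyl ethers under neutral conditions; ring D has no benzylic C–O bond and the conjugated C2=C3 bond is reduced more slowly than the ethers are cleaved.

## Compound list

1 | 2-iodoresorcinol | Oc1cccc(O)c1I | starting material
2 | 2-iodo-1,3-bis(methoxymethoxy)benzene | COCOc1cccc(OCOC)c1I | intermediate
3 | L-malic acid | OC(=O)C[C@H](O)C(=O)O | starting material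
4 | [(4S)-2,2-dimethyl-5-oxo-1,3-dioxolan-4-yl]acetic acid | CC1(C)OC(=O)[C@H](CC(=O)O)O1 | intermediate
5 | N-hydroxyphthalimide | ON1C(=O)c2ccccc2C1=O | starting material
6 | 1,3-dioxoisoindolin-2-yl 2-[(4S)-2,2-dimethyl-5-oxo-1,3-dioxolan-4-yl]acetate | CC1(C)OC(=O)[C@H](CC(=O)ON2C(=O)c3ccccc3C2=O)O1 | intermediate
7 | (5S)-5-[2,6-bis(methoxymethoxy)benzyl]-2,2-dimethyl-1,3-dioxolan-4-one | CC1(C)OC(=O)[C@H](Cc2c(OCOC)cccc2OCOC)O1 | intermediate
8 | (2S)-1-[2,6-bis(methoxymethoxy)phenyl]-3-methylbutane-2,3-diol | CC(C)(O)[C@@H](O)Cc1c(OCOC)cccc1OCOC | intermediate
9 | 2-[(2S)-2,3-dihydroxy-3-methylbutyl]benzene-1,3-diol | CC(C)(O)[C@@H](O)Cc1c(O)cccc1O | intermediate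
10 | (3S)-2,2-dimethylchroman-3,5-diol | CC1(C)Oc2cccc(O)c2C[C@@H]1O | intermediate
11 | (3S)-3,5-dihydroxy-2,2-dimethylchroman-6-carbaldehyde | CC1(C)Oc2ccc(C=O)c(O)c2C[C@@H]1O | intermediate
12 | (3S)-5-(benzyloxy)-3-hydroxy-2,2-dimethylchroman-6-carbaldehyde | CC1(C)Oc2ccc(C=O)c(OCc3ccccc3)c2C[C@@H]1O | intermediate
13 | 2,4,6-trihydroxyacetophenone | CC(=O)c1c(O)cc(O)cc1O | starting material
14 | 1-[2,4-bis(benzyloxy)-6-hydroxyphenyl]ethan-1-one | CC(=O)c1c(O)cc(OCc2ccccc2)cc1OCc1ccccc1 | intermediate
15 | (2E)-1-[2,4-bis(benzyloxy)-6-hydroxyphenyl]-3-[(3S)-5-(benzyloxy)-3-hydroxy-2,2-dimethylchroman-6-yl]prop-2-en-1-one | CC1(C)Oc2ccc(/C=C/C(=O)c3c(O)cc(OCc4ccccc4)cc3OCc3ccccc3)c(OCc3ccccc3)c2C[C@@H]1O | intermediate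
16 | 1-[2,4-bis(benzyloxy)-6-hydroxyphenyl]-2-[(3S)-5-(benzyloxy)-3-hydroxy-2,2-dimethylchroman-6-yl]-3,3-dimethoxypropan-1-one (both epimers at C2 of the propanone) | CC1(C)Oc2ccc(C(C(OC)OC)C(=O)c3c(O)cc(OCc4ccccc4)cc3OCc3ccccc3)c(OCc3ccccc3)c2C[C@@H]1O | intermediate
17 | 5,7-bis(benzyloxy)-3-[(3S)-5-(benzyloxy)-3-hydroxy-2,2-dimethylchroman-6-yl]-4H-chromen-4-one | CC1(C)Oc2ccc(-c3coc4cc(OCc5ccccc5)cc(OCc5ccccc5)c4c3=O)c(OCc3ccccc3)c2C[C@@H]1O | intermediate
18 | 5,7-dihydroxy-3-[(3S)-3,5-dihydroxy-2,2-dimethylchroman-6-yl]-4H-chromen-4-one (CNP0318808.1) | CC1(C)Oc2ccc(-c3coc4cc(O)cc(O)c4c3=O)c(O)c2C[C@@H]1O | target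

## Step count and least certain steps

Total: 13 steps. Longest linear sequence: 11 steps (3 to 18 through steps 2, 3, 4, 5, 6, 7, 8, 9, 11, 12, 13).

**Step 4 (key step).**
- Risk: oxidative addition and radical capture at the doubly ortho-substituted aryl nickel centre may be slow. Hydrodeiodination of the aryl iodide and reduction or dimerisation of the alkyl radical would then consume both partners.
- Fallback, from 2 back to the route at 8: the same C3'–C4'' bond is made by polar chemistry. Iodine–magnesium exchange on 2 (i-PrMgCl·LiCl, THF, −20 °C) gives the aryl Grignard reagent. With CuI (10 mol%) it should open commercial methyl (S)-glycidate at the terminal carbon and give methyl (2S)-3-[2,6-bis(methoxymethoxy)phenyl]-2-hydroxypropanoate F1. Excess MeMgBr converts the ester of F1 into the tertiary carbinol and gives 8. The stereocenter then comes from the glycidate, whose C2–O bond is not touched. This path is shorter, but it gives up malic acid as the chiral source.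

**Step 7.**
- Risk: the tertiary cation next to the carbinol can undergo a 1,2-hydride shift from C3'' (pinacol rearrangement), which would erase the stereocenter. Intermolecular C-alkylation of the electron-rich ring is a second possibility.
- Fallback, from 9 back to the route at 10: ring D is closed by 6-endo opening of an epoxide made with retention.
  - BnBr and K2CO3 in acetone benzylate only the phenols and give (2S)-1-[2,6-bis(benzyloxy)phenyl]-3-methylbutane-2,3-diol F2.
  - A one-flask sequence (MeC(OMe)3 with pyridinium tosylate, then Me3SiCl, then K2CO3 in MeOH) passes through the cyclic orthoacetate (5S)-5-[2,6-bis(benzyloxy)benzyl]-2-methoxy-2,4,4-trimethyl-1,3-dioxolane F3 and the chloro acetate (2S)-1-[2,6-bis(benzyloxy)phenyl]-3-chloro-3-methylbutan-2-yl acetate F4. It gives the epoxide (3S)-3-[2,6-bis(benzyloxy)benzyl]-2,2-dimethyloxirane F5 with overall retention at C3''.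
  - Neutral hydrogenolysis (H2, Pd/C, EtOAc) frees 2-{[(2S)-3,3-dimethyloxiran-2-yl]methyl}benzene-1,3-diol F6.
  - Catalytic camphorsulfonic acid in CH2Cl2 at 0 °C should direct a phenol of F6 to the tertiary epoxide carbon and give 10.

**Step 12.**
- Risk: the thallium salt may oxidise the electron-rich ring B, or the free chalcone hydroxyl may close onto the α-carbon instead of the aryl shift taking place. Partial loss of the C5 benzyl group in the acid stage is harmless, because step 13 removes it anyway.
- Fallback, from 15 back to the route at 17: NaOAc in refluxing EtOH isomerises 15 to the flavanone 5,7-bis(benzyloxy)-2-[(3S)-5-(benzyloxy)-3-hydroxy-2,2-dimethylchroman-6-yl]chroman-4-one F7 (both C2 epimers). PhI(OH)OTs (trivalent iodine) in MeOH/HC(OMe)3 then effects the 2,3-aryl shift of F7 with dehydrogenation and gives 17.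

**Step 13.**
- Risk: over-reduction of the C2=C3 bond of ring C may compete with cleavage of the last benzyl ether.
- Fallback, from 17 directly to 18: Lewis-acid debenzylation with BCl3 and pentamethylbenzene as cation scavenger in CH2Cl2 at −78 °C. It uses no hydrogen and creates no new intermediate.

## Further compounds

F1 | step 4 | methyl (2S)-3-[2,6-bis(methoxymethoxy)phenyl]-2-hydroxypropanoate | COC(=O)[C@@H](O)Cc1c(OCOC)cccc1OCOC
F2 | step 7 | (2S)-1-[2,6-bis(benzyloxy)phenyl]-3-methylbutane-2,3-diol | CC(C)(O)[C@@H](O)Cc1c(OCc2ccccc2)cccc1OCc1ccccc1
F3 | step 7 | (5S)-5-[2,6-bis(benzyloxy)benzyl]-2-methoxy-2,4,4-trimethyl-1,3-dioxolane (both epimers at C2) | COC1(C)O[C@@H](Cc2c(OCc3ccccc3)cccc2OCc2ccccc2)C(C)(C)O1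
F4 | step 7 | (2S)-1-[2,6-bis(benzyloxy)phenyl]-3-chloro-3-methylbutan-2-yl acetate | CC(=O)O[C@@H](Cc1c(OCc2ccccc2)cccc1OCc1ccccc1)C(C)(C)Cl
F5 | step 7 | (3S)-3-[2,6-bis(benzyloxy)benzyl]-2,2-dimethyloxirane | CC1(C)O[C@H]1Cc1c(OCc2ccccc2)cccc1OCc1ccccc1
F6 | step 7 | 2-{[(2S)-3,3-dimethyloxiran-2-yl]methyl}benzene-1,3-diol | CC1(C)O[C@H]1Cc1c(O)cccc1O
F7 | step 12 | 5,7-bis(benzyloxy)-2-[(3S)-5-(benzyloxy)-3-hydroxy-2,2-dimethylchroman-6-yl]chroman-4-one (both epimers at C2) | CC1(C)Oc2ccc(C3CC(=O)c4c(OCc5ccccc5)cc(OCc5ccccc5)cc4O3)c(OCc3ccccc3)c2C[C@@H]1O
F0 | step 13 | none | none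
A1 | alternative 1 | 5,7-bis(benzyloxy)-3-[(3S)-5-(benzyloxy)-3-hydroxy-2,2-dimethylchroman-6-yl]-4H-chromen-4-one (5,7,2'-tri-O-benzyl ether of the target) | CC1(C)Oc2ccc(-c3coc4cc(OCc5ccccc5)cc(OCc5ccccc5)c4c3=O)c(OCc3ccccc3)c2C[C@@H]1O
A2 | alternative 1 | 5,7-bis(benzyloxy)-3-[2-(benzyloxy)-4-[(tert-butyldimethylsilyl)oxy]-3-{[(2S)-3,3-dimethyloxiran-2-yl]methyl}phenyl]-4H-chromen-4-one | CC1(C)O[C@H]1Cc1c(O[Si](C)(C)C(C)(C)C)ccc(-c2coc3cc(OCc4ccccc4)cc(OCc4ccccc4)c3c2=O)c1OCc1ccccc1
A3 | alternative 2 | 2-[(3S)-3,5-bis(benzyloxy)-2,2-dimethylchroman-6-yl]-3-oxo-3-[2,4,6-tris(benzyloxy)phenyl]propanal | CC1(C)Oc2ccc(C(C=O)C(=O)c3c(OCc4ccccc4)cc(OCc4ccccc4)cc3OCc3ccccc3)c(OCc3ccccc3)c2C[C@@H]1OCc1ccccc1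
A4 | alternative 2 | {3-[(3S)-3,5-bis(benzyloxy)-2,2-dimethylchroman-6-yl]oxiran-2-yl}[2,4,6-tris(benzyloxy)phenyl]methanone (epoxide configuration not specified) | CC1(C)Oc2ccc(C3OC3C(=O)c3c(OCc4ccccc4)cc(OCc4ccccc4)cc3OCc3ccccc3)c(OCc3ccccc3)c2C[C@@H]1OCc1ccccc1
A5 | alternative 3 | 5,7-bis(benzyloxy)-3-[(3S)-3,5-bis(benzyloxy)-2,2-dimethylchroman-6-yl]-4H-chromen-4-one (tetra-O-benzyl ether of the target) | CC1(C)Oc2ccc(-c3coc4cc(OCc5ccccc5)cc(OCc5ccccc5)c4c3=O)c(OCc3ccccc3)c2C[C@@H]1OCc1ccccc1
A6 | alternative 3 | 5,7-bis(benzyloxy)-2-[(3S)-3,5-bis(benzyloxy)-2,2-dimethylchroman-6-yl]chroman-4-one (both epimers at C2) | CC1(C)Oc2ccc(C3CC(=O)c4c(OCc5ccccc5)cc(OCc5ccccc5)cc4O3)c(OCc3ccccc3)c2C[C@@H]1OCc1ccccc1
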